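**Strategy.** Everything rests on cutting the oxolane at O1–C2. Ring C3 is flanked by two oxygen-bearing one-carbon units, ring C2 and the exocyclic carbinol carbon, so it can be traced back to the 3-position of a symmetric oxetane carried by (S)-3-[4-(benzyloxy)-3-methoxyphenyl]-2-(oxetan-3-yl)propan-1-ol, whose stereocentre (future C4) comes from an Evans alkylation. In the key step a chiral cobalt Lewis acid lets the primary hydroxyl open one of the two diastereotopic oxetane CH2 groups: one operation closes the oxolane, sets C3 trans to the C4 arylmethyl group and liberates the CH2OH that is afterwards oxidised and arylated. Benzyl ethers mask both phenols until the final hydrogenolysis.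

Key step: step 8

Assumption: which antipode of the cobalt catalyst reinforces the substrate's own trans preference cannot be derived with certainty from models; a small-scale comparison of the two is relied on to show which is the matched one.

**Step 1**
Reactants: 1 (S)-4-benzyl-2-oxazolidinone; 2 bromoacetyl bromide
Product: 4 (4S)-4-benzyl-3-(2-bromoacetyl)-1,3-oxazolidin-2-one, via lithium oxazolidinonide 3 (not isolated)
Conditions: nBuLi (1.0 equiv), THF, −78 °C; then 2, −78 to 0 °C
Reagents that add atoms: none
Why: N-acylation of the lithiated oxazolidinone at the acyl bromide carbon is a standard imide formation at low temperature, and the auxiliary stereocentre is not involved.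

**Step 2**
Reactants: 4 (4S)-4-benzyl-3-(2-bromoacetyl)-1,3-oxazolidin-2-one
Product: 5 diethyl {2-[(4S)-4-benzyl-2-oxo-1,3-oxazolidin-3-yl]-2-oxoethyl}phosphonate
Conditions: P(OEt)3 (1.5 equiv, neat), 90 °C, EtBr distilled off
Reagents that add atoms: triethyl phosphite, CCOP(OCC)OCC
Why: Michaelis–Arbuzov reaction, in which the activated primary α-bromo imide is displaced by the phosphite and the phosphonium intermediate loses bromoethane to give the phosphonate.

**Step 3**
Reactants: 5 diethyl {2-[(4S)-4-benzyl-2-oxo-1,3-oxazolidin-3-yl]-2-oxoethyl}phosphonate; 6 oxetan-3-one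
Product: 7 (4S)-4-benzyl-3-[2-(oxetan-3-ylidene)acetyl]-1,3-oxazolidin-2-one
Conditions: LiCl, iPr2NEt, MeCN, 0 °C to rt
Reagents that add atoms: none
Why: Horner–Wadsworth–Emmons olefination under mild LiCl/amine activation suits the imide and the strained, highly electrophilic ketone, the symmetric oxetane leaves no alkene-geometry question, and building the acyl unit on the auxiliary avoids free oxetan-3-ylacetic acid, which can lactonise by opening its own ring.

**Step 4**
Reactants: 7 (4S)-4-benzyl-3-[2-(oxetan-3-ylidene)acetyl]-1,3-oxazolidin-2-one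
Product: 8 (4S)-4-benzyl-3-[2-(oxetan-3-yl)acetyl]-1,3-oxazolidin-2-one
Conditions: H2 (1 atm), 10% Pd/C, EtOAc, rt
Reagents that add atoms: none
Why: Heterogeneous catalytic hydrogenation saturates the conjugated trisubstituted alkene, as is routine for oxetan-3-ylidene acetates, while the oxetane and the C-benzyl group of the auxiliary are inert; no stereocentre arises because oxetane C3 keeps two identical CH2 arms.

**Step 5**
Reactants: 9 [4-(benzyloxy)-3-methoxyphenyl]methanol
Product: 10 1-(benzyloxy)-4-(bromomethyl)-2-methoxybenzene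
Conditions: PBr3 (0.4 equiv), Et2O, 0 °C
Reagents that add atoms: phosphorus tribromide, BrP(Br)Br
Why: Bromination of an electron-rich benzylic alcohol through its phosphite ester (nucleophilic substitution by bromide) is fast at 0 °C and leaves the aryl ethers untouched; the bromide is used fresh.

**Step 6**
Reactants: 8 (4S)-4-benzyl-3-[2-(oxetan-3-yl)acetyl]-1,3-oxazolidin-2-one; 10 1-(benzyloxy)-4-(bromomethyl)-2-methoxybenzene
Product: 12 (4S)-4-benzyl-3-{(2S)-3-[4-(benzyloxy)-3-methoxyphenyl]-2-(oxetan-3-yl)propanoyl}-1,3-oxazolidin-2-one, via sodium Z-enolate 11 (not isolated)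
Conditions: NaN(SiMe3)2 (1.1 equiv), THF, −78 °C; then 10 (1.5 equiv), −78 to −40 °C
Reagents that add atoms: none
Why: Evans alkylation, in which the chelated Z-enolate is shielded on one face by the benzyl group of the (S)-auxiliary so that the benzylic bromide enters from the other face and sets the α-centre (future ring C4) as S, while the oxetane oxygen, being γ to the enolate carbon, cannot be eliminated.

**Step 7**
Reactants: 12 (4S)-4-benzyl-3-{(2S)-3-[4-(benzyloxy)-3-methoxyphenyl]-2-(oxetan-3-yl)propanoyl}-1,3-oxazolidin-2-one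
Product: 13 (2S)-3-[4-(benzyloxy)-3-methoxyphenyl]-2-(oxetan-3-yl)propan-1-ol
Conditions: LiBH4 (2 equiv), H2O (1 equiv), Et2O/THF, 0 °C; aq. NaOH work-up
Reagents that add atoms: none
Why: Reductive cleavage of the imide by hydride attack at the exocyclic carbonyl gives the primary alcohol and returns the auxiliary without touching the α-stereocentre, the oxetane or the benzyl ether, and the basic work-up protects the acid-sensitive hydroxy-oxetane.

**Step 8**
Reactants: 13 (2S)-3-[4-(benzyloxy)-3-methoxyphenyl]-2-(oxetan-3-yl)propan-1-ol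
Product: 14 {(3R,4S)-4-[4-(benzyloxy)-3-methoxybenzyl]oxolan-3-yl}methanol
Conditions: [N,N'-bis(3,5-di-tert-butylsalicylidene)-trans-cyclohexane-1,2-diaminato]Co(OTf) (trivalent cobalt, 5 mol%, the matched enantiomer), MeCN, rt; filtration through Et3N-deactivated silica
Reagents that add atoms: none
Why: The cationic cobalt centre (trivalent) coordinates the oxetane oxygen and the tethered primary hydroxyl displaces it at one ring CH2 in a bimolecular-type substitution, forming O1–C2 as the four-membered ring opens and its strain is released. The closest known reaction type is the (salen)Co-catalysed enantioselective intramolecular opening of 3-substituted oxetanes by pendant alcohols, which gives 3-(hydroxymethyl)oxolanes. The oxolane closes in the 5-exo-tet mode, since the departing oxygen lies outside the new ring. The one new stereocentre, ring C3, is fixed only by which of the two diastereotopic CH2 groups is attacked: the existing S centre at C4 favours the closure that places the liberated CH2OH arm anti to the arylmethyl group, and the catalyst antipode is chosen to reinforce that choice. The step therefore needs group selectivity between the two oxetane methylenes, secured by the adjacent stereocentre together with the matched catalyst. No bond to C4 is made or broken, so its configuration from step 6 is carried through.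

**Step 9**
Reactants: 14 {(3R,4S)-4-[4-(benzyloxy)-3-methoxybenzyl]oxolan-3-yl}methanol
Product: 15 (3S,4S)-4-[4-(benzyloxy)-3-methoxybenzyl]oxolane-3-carbaldehyde
Conditions: DMP (1.3 equiv), CH2Cl2, 0 °C to rt; used crude
Reagents that add atoms: none
Why: Dess–Martin oxidation converts the primary alcohol to the aldehyde under nearly neutral conditions, and since the trans arrangement at C3/C4 is the more stable one, any α-epimerisation would be self-correcting.

**Step 10**
Reactants: 16 4-bromo-2,6-dimethoxyphenol
Product: 17 2-(benzyloxy)-5-bromo-1,3-dimethoxybenzene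
Conditions: BnBr, K2CO3, DMF, rt
Reagents that add atoms: benzyl bromide, BrCc1ccccc1
Why: Williamson ether synthesis on the phenoxide masks the acidic phenol so that the aryl bromide can be turned into a Grignard reagent.

**Step 11**
Reactants: 17 2-(benzyloxy)-5-bromo-1,3-dimethoxybenzene; 15 (3S,4S)-4-[4-(benzyloxy)-3-methoxybenzyl]oxolane-3-carbaldehyde
Product: 19 (S)-[4-(benzyloxy)-3,5-dimethoxyphenyl]{(3S,4S)-4-[4-(benzyloxy)-3-methoxybenzyl]oxolan-3-yl}methanol, via aryl Grignard reagent 18 (not isolated)
Conditions: Mg (I2 cat.), THF, 45 °C; then 15, THF, −78 to 0 °C; H2O quench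
Reagents that add atoms: none
Why: Grignard addition to the aldehyde, in which attack anti to the bulkier ring carbon C4 in the staggered transition state and attack on a magnesium chelate between the carbonyl and ring oxygens both expose the same face and should favour the S carbinol, whose epimer is removed by chromatography.

**Step 12**
Reactants: 19 (S)-[4-(benzyloxy)-3,5-dimethoxyphenyl]{(3S,4S)-4-[4-(benzyloxy)-3-methoxybenzyl]oxolan-3-yl}methanol
Product: 20 (S)-(4-hydroxy-3,5-dimethoxyphenyl)[(3S,4S)-4-(4-hydroxy-3-methoxybenzyl)oxolan-3-yl]methanol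
Conditions: H2 (1 atm), 10% Pd/C, EtOAc/EtOH, rt, stopped at full conversion
Reagents that add atoms: none
Why: Catalytic hydrogenolysis of aryl benzyl ethers under neutral conditions is much faster than cleavage of the secondary benzylic C–OH bond, so both phenols should be released with all three stereocentres untouched.

**Compound list**
1 | (S)-4-benzyl-2-oxazolidinone | O=C1N[C@@H](Cc2ccccc2)CO1 | starting material
2 | bromoacetyl bromide | BrCC(Br)=O | starting material
3 | lithium salt of (S)-4-benzyl-2-oxazolidinone (N-lithiated) | [Li+].O=C1[N-][C@@H](Cc2ccccc2)CO1 | intermediate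
4 | (4S)-4-benzyl-3-(2-bromoacetyl)-1,3-oxazolidin-2-one | O=C(CBr)N1[C@@H](Cc2ccccc2)COC1=O | intermediate
5 | diethyl {2-[(4S)-4-benzyl-2-oxo-1,3-oxazolidin-3-yl]-2-oxoethyl}phosphonate | CCOP(=O)(CC(=O)N1[C@@H](Cc2ccccc2)COC1=O)OCC | intermediate
6 | oxetan-3-one | O=C1COC1 | starting material
7 | (4S)-4-benzyl-3-[2-(oxetan-3-ylidene)acetyl]-1,3-oxazolidin-2-one | O=C(C=C1COC1)N1[C@@H](Cc2ccccc2)COC1=O | intermediate
8 | (4S)-4-benzyl-3-[2-(oxetan-3-yl)acetyl]-1,3-oxazolidin-2-one | O=C(CC1COC1)N1[C@@H](Cc2ccccc2)COC1=O | intermediate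
9 | [4-(benzyloxy)-3-methoxyphenyl]methanol (O-benzylvanillyl alcohol, commercial) | COc1cc(CO)ccc1OCc1ccccc1 | starting material
10 | 1-(benzyloxy)-4-(bromomethyl)-2-methoxybenzene | COc1cc(CBr)ccc1OCc1ccccc1 | intermediate
11 | sodium Z-enolate of 8 | [Na+].[O-]/C(=C\C1COC1)N1[C@@H](Cc2ccccc2)COC1=O | intermediate
12 | (4S)-4-benzyl-3-{(2S)-3-[4-(benzyloxy)-3-methoxyphenyl]-2-(oxetan-3-yl)propanoyl}-1,3-oxazolidin-2-one | COc1cc(C[C@H](C(=O)N2[C@@H](Cc3ccccc3)COC2=O)C2COC2)ccc1OCc1ccccc1 | intermediate
13 | (2S)-3-[4-(benzyloxy)-3-methoxyphenyl]-2-(oxetan-3-yl)propan-1-ol | COc1cc(C[C@H](CO)C2COC2)ccc1OCc1ccccc1 | intermediate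
14 | {(3R,4S)-4-[4-(benzyloxy)-3-methoxybenzyl]oxolan-3-yl}methanol (trans) | COc1cc(C[C@@H]2COC[C@H]2CO)ccc1OCc1ccccc1 | intermediate
15 | (3S,4S)-4-[4-(benzyloxy)-3-methoxybenzyl]oxolane-3-carbaldehyde (trans) | COc1cc(C[C@@H]2COC[C@H]2C=O)ccc1OCc1ccccc1 | intermediate
16 | 4-bromo-2,6-dimethoxyphenol | COc1cc(Br)cc(OC)c1O | starting material
17 | 2-(benzyloxy)-5-bromo-1,3-dimethoxybenzene | COc1cc(Br)cc(OC)c1OCc1ccccc1 | intermediate
18 | [4-(benzyloxy)-3,5-dimethoxyphenyl]magnesium bromide | COc1cc([Mg]Br)cc(OC)c1OCc1ccccc1 | intermediate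
19 | (S)-[4-(benzyloxy)-3,5-dimethoxyphenyl]{(3S,4S)-4-[4-(benzyloxy)-3-methoxybenzyl]oxolan-3-yl}methanol | COc1cc(C[C@@H]2COC[C@H]2[C@H](O)c2cc(OC)c(OCc3ccccc3)c(OC)c2)ccc1OCc1ccccc1 | intermediate
20 | (S)-(4-hydroxy-3,5-dimethoxyphenyl)[(3S,4S)-4-(4-hydroxy-3-methoxybenzyl)oxolan-3-yl]methanol | COc1cc(C[C@@H]2COC[C@H]2[C@H](O)c2cc(OC)c(O)c(OC)c2)ccc1O | target

**Step count.** Total: 12 steps. Longest linear sequence: 10 steps (steps 1, 2, 3, 4, 6, 7, 8, 9, 11, 12).

**Steps most likely to fail**

1. Step 8. What may go wrong: weak discrimination between the two oxetane CH2 groups, or slow turnover with this oxetane that carries hydrogen at C3, so that cis and trans oxolanes form together. The fallback sets out from 13 and comes back at 15. Compound 13 is cyclised with an achiral acid (TsOH·H2O cat., CH2Cl2, rt) without regard to selectivity, giving 14 together with its cis isomer {(3S,4S)-4-[4-(benzyloxy)-3-methoxybenzyl]oxolan-3-yl}methanol F1. The mixture is oxidised with DMP to 15 and the cis aldehyde (3R,4S)-4-[4-(benzyloxy)-3-methoxybenzyl]oxolane-3-carbaldehyde F2. Brief treatment with DBU (cat., CH2Cl2, rt) should then epimerise the now acidic C3 centre toward the more stable trans aldehyde 15. C3 is thus set by thermodynamic control instead of by the catalyst. Ring opening by β-elimination is not expected, because it would be the reverse of a 5-endo-trig closure.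

2. Step 11. What may go wrong: poor facial selectivity at the aldehyde and loss of material by enolisation under the basic Grignard reagent. The fallback sets out from 15 and comes back at 19. The addition is run for conversion only, and the mixture of 19 and its carbinol epimer (R)-[4-(benzyloxy)-3,5-dimethoxyphenyl]{(3S,4S)-4-[4-(benzyloxy)-3-methoxybenzyl]oxolan-3-yl}methanol F3 is oxidised (DMP, CH2Cl2) to the single ketone [4-(benzyloxy)-3,5-dimethoxyphenyl]{(3S,4S)-4-[4-(benzyloxy)-3-methoxybenzyl]oxolan-3-yl}methanone F4. A Corey–Bakshi–Shibata reduction ((R)-Me-CBS oxazaborolidine, BH3·SMe2, THF, −20 °C), with the aryl group as the large substituent, should return 19 under catalyst control. The carbinol centre is then made by C–H instead of C–C bond formation.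

3. Step 12. What may go wrong: over-reduction, that is hydrogenolysis of the benzylic C–OH bond of the electron-rich carbinol alongside debenzylation. The fallback sets out from 15 and comes back at 20; it removes the benzyl ether before the carbinol exists and finishes with silyl ethers. Compound 15 is hydrogenolysed (H2, Pd/C, EtOAc) to (3S,4S)-4-(4-hydroxy-3-methoxybenzyl)oxolane-3-carbaldehyde F5 and silylated (TBSCl, imidazole, DMF) to (3S,4S)-4-[4-(tert-butyldimethylsilyloxy)-3-methoxybenzyl]oxolane-3-carbaldehyde F6. Phenol 16 is silylated in the same way to (4-bromo-2,6-dimethoxyphenoxy)(tert-butyl)dimethylsilane F7 and converted with Mg in THF into [4-(tert-butyldimethylsilyloxy)-3,5-dimethoxyphenyl]magnesium bromide F8. Addition of F8 to F6 should give (S)-[4-(tert-butyldimethylsilyloxy)-3,5-dimethoxyphenyl]{(3S,4S)-4-[4-(tert-butyldimethylsilyloxy)-3-methoxybenzyl]oxolan-3-yl}methanol F9. Bu4NF buffered with AcOH (THF, 0 °C) then releases both phenols to give 20 without a reductive step.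

**Further compounds**
F1 | step 8 | {(3S,4S)-4-[4-(benzyloxy)-3-methoxybenzyl]oxolan-3-yl}methanol (cis) | COc1cc(C[C@@H]2COC[C@@H]2CO)ccc1OCc1ccccc1
F2 | step 8 | (3R,4S)-4-[4-(benzyloxy)-3-methoxybenzyl]oxolane-3-carbaldehyde (cis) | COc1cc(C[C@@H]2COC[C@@H]2C=O)ccc1OCc1ccccc1
F3 | step 11 | (R)-[4-(benzyloxy)-3,5-dimethoxyphenyl]{(3S,4S)-4-[4-(benzyloxy)-3-methoxybenzyl]oxolan-3-yl}methanol | COc1cc(C[C@@H]2COC[C@H]2[C@@H](O)c2cc(OC)c(OCc3ccccc3)c(OC)c2)ccc1OCc1ccccc1
F4 | step 11 | [4-(benzyloxy)-3,5-dimethoxyphenyl]{(3S,4S)-4-[4-(benzyloxy)-3-methoxybenzyl]oxolan-3-yl}methanone | COc1cc(C[C@@H]2COC[C@H]2C(=O)c2cc(OC)c(OCc3ccccc3)c(OC)c2)ccc1OCc1ccccc1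
F5 | step 12 | (3S,4S)-4-(4-hydroxy-3-methoxybenzyl)oxolane-3-carbaldehyde | COc1cc(C[C@@H]2COC[C@H]2C=O)ccc1O
F6 | step 12 | (3S,4S)-4-[4-(tert-butyldimethylsilyloxy)-3-methoxybenzyl]oxolane-3-carbaldehyde | COc1cc(C[C@@H]2COC[C@H]2C=O)ccc1O[Si](C)(C)C(C)(C)C
F7 | step 12 | (4-bromo-2,6-dimethoxyphenoxy)(tert-butyl)dimethylsilane | COc1cc(Br)cc(OC)c1O[Si](C)(C)C(C)(C)C
F8 | step 12 | [4-(tert-butyldimethylsilyloxy)-3,5-dimethoxyphenyl]magnesium bromide | COc1cc([Mg]Br)cc(OC)c1O[Si](C)(C)C(C)(C)C
F9 | step 12 | (S)-[4-(tert-butyldimethylsilyloxy)-3,5-dimethoxyphenyl]{(3S,4S)-4-[4-(tert-butyldimethylsilyloxy)-3-methoxybenzyl]oxolan-3-yl}methanol | COc1cc(C[C@@H]2COC[C@H]2[C@H](O)c2cc(OC)c(O[Si](C)(C)C(C)(C)C)c(OC)c2)ccc1O[Si](C)(C)C(C)(C)C
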